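The route rests on cutting the bond between chain carbon C7 and C1 of the syringyl (4-hydroxy-3,5-dimethoxyphenyl) ring. The key step is a redox-relay Heck arylation of a racemic vinyl carbinol, made by aldol addition of zingerone to acrolein, with 4-iodo-2,6-dimethoxyphenol. It exploits the 1,3-relationship between the aryl-bearing C7 and the oxygen on C5: the aryl group enters at C7 and β-hydride elimination from the C5 carbinol delivers the C5 ketone, so one operation joins both halves and gives the heptane-3,5-dione. Double asymmetric hydrogenation with RuCl2[(S)-BINAP] then sets both carbinol centres (3S,5S, anti) at once. No protecting group is needed.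

Key step: step 3

Remark: chain carbons are numbered C1 (CH2 on the guaiacyl ring) to C7 (CH2 on the syringyl ring); dione 8 is written as the diketone although it should exist largely as its enol.

Step 1
Reactants: 1 2,6-dimethoxyphenol
Product: 2 4-iodo-2,6-dimethoxyphenol
Conditions: I2 (1.05 equiv), NaHCO3, THF/H2O, 0 °C to rt
Reagents that add atoms: iodine, II
Why: Electrophilic aromatic iodination of the phenoxide; both positions ortho to the oxygen carry methoxy groups, so the para position is the only one the phenoxide activates and should be iodinated selectively under mild bicarbonate conditions that keep oxidative phenol coupling slow.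

Step 2
Reactants: 3 zingerone [4-(4-hydroxy-3-methoxyphenyl)butan-2-one]; 4 acrolein
Product: 6 rac-5-hydroxy-1-(4-hydroxy-3-methoxyphenyl)hept-6-en-3-one, via dilithium phenoxide enolate 5 (not isolated)
Conditions: LiN(i-Pr)2 (2.2 equiv), THF, −78 °C; acrolein (1.1 equiv), −78 °C; AcOH quench at −78 °C
Reagents that add atoms: none
Why: Kinetic deprotonation of the phenoxide ketone by the hindered amide base at the methyl group gives the terminal lithium enolate, which should add 1,2 to acrolein at low temperature (lithium enolate aldol addition); the C5 carbinol centre is formed racemic on purpose because step 3 erases it.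

Step 3
Reactants: 6 rac-5-hydroxy-1-(4-hydroxy-3-methoxyphenyl)hept-6-en-3-one; 2 4-iodo-2,6-dimethoxyphenol
Product: 8 1-(4-hydroxy-3,5-dimethoxyphenyl)-7-(4-hydroxy-3-methoxyphenyl)heptane-3,5-dione, via C5 enol 7 (not isolated)
Conditions: Pd(OAc)2 (5 mol %), Bu4NCl (1 equiv), NaHCO3 (3 equiv), DMF, 45 °C, argon
Reagents that add atoms: none
Why: Zerovalent palladium, formed in the flask from Pd(OAc)2, inserts into the C–I bond of 2, the arylpalladium iodide adds syn across the monosubstituted C6=C7 double bond of 6 with the aryl group on the unsubstituted terminus C7 and palladium on C6, and β-hydride elimination of the hydrogen on the carbinol carbon C5 gives enol 7, which tautomerises to the C5 ketone. The closest known reaction type is the Heck arylation of secondary allylic alcohols to β-aryl ketones under ligand-free, phase-transfer conditions (chloride salt, bicarbonate). No ring is closed and no stereocentre is created; the racemic C5 centre of 6 is consumed as the internal reductant, so the step is redox-neutral and leaves C3 and C5 both as carbonyl groups for step 4. Three selectivities are needed: aryl delivery to C7 and not C6, which the terminal position of the alkene secures; β-hydride elimination toward C5–H and not toward the benzylic C7–H, which the adjacent hydroxyl group favours in the absence of silver salts and which leads on to the strongly stabilised enolised 1,3-diketone; and survival of the β-hydroxy ketone of 6, which the weak base and the low temperature made possible by the aryl iodide should secure. The free phenols of both partners are expected to be tolerated, as they are in Heck reactions of iodophenols in general.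

Step 4
Reactants: 8 1-(4-hydroxy-3,5-dimethoxyphenyl)-7-(4-hydroxy-3-methoxyphenyl)heptane-3,5-dione
Product: 11 (3S,5S)-1-(4-hydroxy-3-methoxyphenyl)-7-(4-hydroxy-3,5-dimethoxyphenyl)heptane-3,5-diol, via C5-hydroxy ketone 9 (not isolated), via C3-hydroxy ketone 10 (not isolated)
Conditions: RuCl2[(S)-BINAP] (1 mol %), H2 (80 atm), MeOH, 50 °C
Reagents that add atoms: none
Why: Noyori asymmetric hydrogenation of a 1,3-diketone, in which each carbonyl is reduced through a chelate to ruthenium under control of the (S)-BINAP ligand and the second reduction is matched with the first carbinol, so that the anti (3S,5S)-diol should result with the sense of induction established for pentane-2,4-dione, while phenols and aryl ethers stay untouched.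

Compound list
1 | 2,6-dimethoxyphenol | COc1cccc(OC)c1O | starting material
2 | 4-iodo-2,6-dimethoxyphenol | COc1cc(I)cc(OC)c1O | intermediate
3 | zingerone [4-(4-hydroxy-3-methoxyphenyl)butan-2-one] | COc1cc(CCC(C)=O)ccc1O | starting material
4 | acrolein (prop-2-enal) | C=CC=O | starting material
5 | dilithium phenoxide enolate of zingerone (terminal enolate) | [Li+].[Li+].COc1cc(CCC(=C)[O-])ccc1[O-] | intermediate
6 | rac-5-hydroxy-1-(4-hydroxy-3-methoxyphenyl)hept-6-en-3-one | COc1cc(CCC(=O)CC(O)C=C)ccc1O | intermediate
7 | 5-hydroxy-7-(4-hydroxy-3,5-dimethoxyphenyl)-1-(4-hydroxy-3-methoxyphenyl)hept-5-en-3-one (C5 enol) | COc1cc(CCC(=O)CC(O)=CCc2cc(OC)c(O)c(OC)c2)ccc1O | intermediate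
8 | 1-(4-hydroxy-3,5-dimethoxyphenyl)-7-(4-hydroxy-3-methoxyphenyl)heptane-3,5-dione | COc1cc(CCC(=O)CC(=O)CCc2cc(OC)c(O)c(OC)c2)ccc1O | intermediate
9 | (5S)-5-hydroxy-7-(4-hydroxy-3,5-dimethoxyphenyl)-1-(4-hydroxy-3-methoxyphenyl)heptan-3-one | COc1cc(CCC(=O)C[C@@H](O)CCc2cc(OC)c(O)c(OC)c2)ccc1O | intermediate
10 | (5S)-5-hydroxy-1-(4-hydroxy-3,5-dimethoxyphenyl)-7-(4-hydroxy-3-methoxyphenyl)heptan-3-one | COc1cc(CC[C@H](O)CC(=O)CCc2cc(OC)c(O)c(OC)c2)ccc1O | intermediate
11 | (3S,5S)-1-(4-hydroxy-3-methoxyphenyl)-7-(4-hydroxy-3,5-dimethoxyphenyl)heptane-3,5-diol | COc1cc(CC[C@H](O)C[C@@H](O)CCc2cc(OC)c(O)c(OC)c2)ccc1O | target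

Total step count: 4. Longest linear sequence: 3 steps (3 to 6 to 8 to 11, or 1 to 2 to 8 to 11).

Steps most likely to fail

Step 3. The alkylpalladium intermediate may eliminate toward the benzylic C7–H and give the styrenyl carbinol instead of the ketone, or the β-hydroxy ketone of 6 may dehydrate under the basic coupling conditions before it is arylated. The fallback moves the union from a Heck reaction to a conjugate addition and sets the C5 oxidation level beforehand. Setting out from 6, oxidation of the allylic carbinol with MnO2 (CH2Cl2, rt) would give the vinyl diketone 1-(4-hydroxy-3-methoxyphenyl)hept-6-ene-3,5-dione F1, which would be used at once. Rhodium-catalysed 1,4-addition (Hayashi–Miyaura reaction; [Rh(cod)OH]2, dioxane/H2O, 50 °C) of the commercial boronic ester 2,6-dimethoxy-4-(4,4,5,5-tetramethyl-1,3,2-dioxaborolan-2-yl)phenol F2 to the vinyl ketone of F1 would form the same aryl–C7 bond with no β-hydride elimination involved and come back to the route at 8.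

Step 4. The hydrogenation may stall after the first carbonyl, or the second reduction may lose anti selectivity, for example if the phenols or the enolised diketone hold the catalyst in an unproductive chelate. The fallback sets the second centre by substrate control instead of catalyst control. Setting out from 8, the hydrogenation would be stopped deliberately at the hydroxy ketone stage (lower pressure, shorter time) and the mixture of 9 and 10 isolated. Hydroxyl-directed intramolecular hydride delivery with Me4NBH(OAc)3 (MeCN/AcOH, −30 °C; Evans–Saksena reduction) should then convert both regioisomers into the same anti diol and come back to the route at 11.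

Step 2. Under the strongly basic dianion conditions, proton transfer to the internal enolate, conjugate addition, anionic oligomerisation of acrolein or retro-aldol cleavage on warming may erode the aldol addition. The fallback separates enolisation from C–C bond formation and activates the aldehyde with a Lewis acid. Setting out from 3, LiN(i-Pr)2 (2.2 equiv) followed by Me3SiCl at −78 °C would give the bis-silyl compound 2-methoxy-4-[3-(trimethylsilyloxy)but-3-en-1-yl]phenyl trimethylsilyl ether F3. A Mukaiyama aldol addition of F3 to 4 (BF3·OEt2, CH2Cl2, −78 °C) would give the aryl silyl ether 5-hydroxy-1-[3-methoxy-4-(trimethylsilyloxy)phenyl]hept-6-en-3-one F4, and dilute aqueous acid on work-up would free the phenol and come back to the route at 6.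

Further compounds
F1 | step 3 | 1-(4-hydroxy-3-methoxyphenyl)hept-6-ene-3,5-dione | COc1cc(CCC(=O)CC(=O)C=C)ccc1O
F2 | step 3 | 2,6-dimethoxy-4-(4,4,5,5-tetramethyl-1,3,2-dioxaborolan-2-yl)phenol | COc1cc(B2OC(C)(C)C(C)(C)O2)cc(OC)c1O
F0 | step 4 | none | none
F3 | step 2 | 2-methoxy-4-[3-(trimethylsilyloxy)but-3-en-1-yl]phenyl trimethylsilyl ether | COc1cc(CCC(=C)O[Si](C)(C)C)ccc1O[Si](C)(C)C
F4 | step 2 | 5-hydroxy-1-[3-methoxy-4-(trimethylsilyloxy)phenyl]hept-6-en-3-one | COc1cc(CCC(=O)CC(O)C=C)ccc1O[Si](C)(C)C
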